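Assumption: commercial neryl acetate (1) is used as the geometrically pure (2Z)-ester, so the ring alkene enters the route with fixed Z geometry.

## Analysis of the target

The target is a germacrane-type ten-membered carbocycle. Its ring atoms are lettered here from the allylic acetoxy carbon a through the alkene carbons b and c (c bears the methyl), the methylenes d and e, the epoxide carbons f (CH) and g (quaternary), the methylene h, the second acetoxy carbon i and the isopropyl-bearing carbon j back to a; the formyl carbon on g is k. There is one ring alkene, b=c, of Z geometry (a and d cis), and a cis-fused trisubstituted epoxide (e and h on the same side of the oxirane). The five stereocentres form two clusters. The first is the contiguous triad a (S), j (S), i (R), in which both acetoxy groups are syn to the isopropyl group along h–i–j–a–b. The second is the epoxide pair f (R), g (S). The clusters are insulated from each other by h on one side and by d, e and the alkene on the other, so each has to be set in the absolute sense. Sensitive groups are the α,β-epoxy aldehyde, the two base-labile secondary acetates, and the 1,5-related alkene and epoxide, which invite transannular cyclisation under acid. The hard part is closing a ten-membered ring while keeping the Z alkene and placing a formyl-bearing quaternary epoxide carbon next to a ring CH2. The strategy rests on one feature: i is a carbinol two bonds from g, and g with its branch k and neighbour h is the central carbon of a 2-substituted allyl unit. A carbonyl allylation therefore forms h–i and leaves k as an exocyclic methylene on g beside an oxygen on f, which is a masked epoxy aldehyde.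

## Retrosynthetic reasoning

**End-game functional groups (33 ⇐ 32 ⇐ 31 ⇐ 30).** No skeletal bond is cut. The acetates of 33 are put on last, from diol 32, because every earlier basic step would cleave or shift them. Diol 32 comes from the bis-silyl ether 31, and the aldehyde of 31 from the primary alcohol of 30. The forward steps must oxidise k without touching the epoxide, then remove silicon without opening the epoxy aldehyde.

**Epoxide relay (30 ⇐ 29 ⇐ 28).** The g–O bond of the ring epoxide is cut and oxygen is reconnected between g and k. This makes 30 the Payne isomer of spiro-epoxide 29, and 29 the epoxidation product of allylic alcohol 28. The cut is made here because the ring-closing chemistry delivers exactly a methylene on g next to an oxygen on f. The forward epoxidation must place oxygen on the methylene face erythro to the f hydroxyl. Attack of the f oxygen on g with inversion then gives the cis-fused epoxide and frees k as a primary alcohol.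

**Protecting-group switch (28 ⇐ 27 ⇐ 26).** Only the f hydroxyl may direct the epoxidation. The homoallylic i hydroxyl of 26 is therefore capped in 27 with the same robust silyl group as a, and the more labile silyl ether on f is then removed selectively.

**Ring closure, h–i (26 ⇐ 24).** The bond between the carbinol i and the allylic methylene h is cut, giving the open-chain chloro aldehyde 24. This is the only ring bond whose formation needs no new geometry at an alkene and creates one stereocentre next to an existing one (j). Cutting a–j would demand a macro-aldol that sets two centres at once. Cutting b=c would demand a Z-trisubstituted alkene formed inside a strained ring. The forward reaction must turn the allylic chloride into a nucleophile in the presence of the aldehyde. A zerovalent palladium catalyst with a dialkylzinc does this, and the symmetric 2-substituted allyl unit removes any regiochemical question.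

**Unmasking the two reactive ends (24 ⇐ 23 ⇐ 21 ⇐ 20 ⇐ 19 ⇐ 18).** The aldehyde of 24 is released only in the last step before cyclisation, from the Weinreb amide 23. The allylic chloride of 23 comes from alcohol 21, and 21 from the PMB ether 20. The a silyl ether of 20 and the amide of 19 come from aldol adduct 18. The carbonyl stays at the amide level and the chloride is introduced late so that neither reactive end has to survive the fragment assembly.

**Aldol, a–j (18 ⇐ 16 + 13; 16 ⇐ 14 + 15).** The a–j bond is cut between the (Z)-enal 13 and the isovaleryl imide 16. An auxiliary-controlled syn-aldol sets a and j together, in absolute terms, with a well-understood outcome. It also brings in the isopropyl group and the future aldehyde carbon i as one five-carbon unit, from 14 and 15.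

**Allylic carbinol f, f–g (13 ⇐ 12 ⇐ 11 ⇐ 10 ⇐ 9 ⇐ 8 ⇐ 4 + 6).** The enal 13 comes from allylic acetate 11 by deacetylation (12) and oxidation. The f–g bond is cut between aldehyde 4 and the alkenyl bromide 6, which supplies g, h and k with the h oxygen already in place. The alkenyl addition gives racemic 8, so f is set afterwards by oxidation to enone 9 and catalyst-controlled reduction to 10.

**Source of the Z alkene (4 ⇐ 2 ⇐ 1; 6 ⇐ 5).** Aldehyde 4 contains a, b, c with its methyl, d, e and f. It is the product of excising the isopropylidene end of 1 through epoxide 2, so the Z alkene is bought rather than made. Bromide 6 is the PMB ether of 5.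

## Alternatives that were turned down

**Alternative 1:** [2,3]-Wittig ring contraction, disconnecting a–j.
- Key step: the thirteen-membered bis-allylic ether A2 has a as an O-bound allylic methylene and j as the alkene terminus of a 2-methylallyl ether arm. Excess n-BuLi would carry the i and k hydroxyls as alkoxides and lithiate a. The [2,3]-shift forms a–j, breaks the O–CH2 bond and gives the ten-membered triol A1 with hydroxyl on a and isopropenyl on j.
- For it: ring, C–C bond and both a and j arise in one step. A1 already holds the f=g alkene with its primary allylic alcohol, so the epoxide could be installed by a reagent-controlled Sharpless epoxidation with no epoxide migration. On that point it is stronger than the chosen plan.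
- Against it: A2 has two α-oxy allylic methylenes of similar acidity, so lithiation at the wrong one and [1,2]-shift compete. The configurations at a and j would be relayed only from the i alkoxide through the fold of a thirteen-membered ring, and an all-syn triad is not assured. The isopropenyl group must then be hydrogenated in the presence of two ring alkenes, the three hydroxyls of A1 must be told apart, and A2 itself needs a macro-etherification.
- Comparison: the chosen route sets a and j by an auxiliary-controlled aldol of predictable sense and leaves only i to the ring-forming event, with a correction available.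

**Alternative 2:** Grob fragmentation, reconnecting a to g.
- Key step: in the cis-fused bicyclo[5.3.0]decene mesylate A4, t-BuOK would form the bridgehead alkoxide at a. Cleavage of a–g with loss of the mesylate on f opens the (Z,Z)-cyclodecadienone A3, with a ketone at a and the f=g alkene.
- For it: no medium-ring closure against entropy and transannular strain is needed, and the f=g geometry follows stereospecifically from the anti-periplanar arrangement. On ring formation it is stronger than the chosen plan.
- Against it: A4 needs five defined stereocentres, three of them (a, g, f) sacrificial. In A3, j is α to the new ketone and the i silyloxy group is β to it, so under t-BuOK epimerisation at j and E1cB loss of the i oxygen are likely. The a ketone must then be reduced 1,2 with the right facial sense on a flexible Z-enone, and epoxidation and oxidation-state changes still follow. The route is longer.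
- Comparison: the chosen route carries a as a protected alcohol of secure configuration and never exposes j to strong base next to a carbonyl.

**Alternative 3:** Ramberg–Bäcklund extrusion, disconnecting b=c.
- Key step: the eleven-membered sulfone A6, with sulfur between b and c, would be α-halogenated in situ (CBr2F2, KOH on Al2O3). Collapse through an episulfone with loss of SO2 gives the ten-membered diene acetonide A5.
- For it: the ring is closed earlier by sulfide alkylation, far from the stereocentres and easier than any C–C macrocyclisation. The i centre is set in acyclic chemistry and locked in the acetonide, so its configuration is more secure than in the chosen route. A5 also allows direct directed epoxidation of f=g.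
- Against it: the extrusion must give a Z, trisubstituted alkene, but the geometry follows the uncontrolled episulfone configuration and the ten-membered ring tolerates both isomers. The α-sulfonyl carbanion at b is β to the acetonide oxygen on a, so E1cB opening competes. Sulfur must also be oxidised in the presence of alkenes.
- Comparison: the chosen route takes the Z alkene ready-made from 1 and forms ring and carbon–carbon bond in a single step, with i correctable by oxidation and reduction.

Key step: step 17

## Route

Step 1
Reactants: 1 neryl acetate, (2Z)-3,7-dimethylocta-2,6-dien-1-yl acetate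
Product: 2 racemic (2Z)-6,7-epoxy-3,7-dimethyloct-2-en-1-yl acetate
Conditions: mCPBA (1.05 equiv), NaHCO3, CH2Cl2, 0 °C
Reagents that add atoms: 3-chloroperbenzoic acid, O=C(OO)c1cccc(Cl)c1
Why: Prilezhaev epoxidation should take the electron-rich remote trisubstituted alkene, because the 2,3-alkene is deactivated by the allylic acetoxy group; the new centre is excised in step 2, so its configuration is irrelevant.

Step 2
Reactants: 2 racemic (2Z)-6,7-epoxy-3,7-dimethyloct-2-en-1-yl acetate
Product: 4 (2Z)-3-methyl-6-oxohex-2-en-1-yl acetate, via racemic 6,7-diol 3 (not isolated)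
Conditions: H5IO6 (1.2 equiv), THF/H2O, 0 °C to rt
Reagents that add atoms: none
Why: Periodic acid hydrolyses the epoxide (water enters at the tertiary carbon) and cleaves glycol 3 in the same flask (Malaprade cleavage), giving the aldehyde at f and acetone; the acetate and the Z alkene are untouched.

Step 3
Reactants: 5 2-bromoprop-2-en-1-ol
Product: 6 1-{[(2-bromoprop-2-en-1-yl)oxy]methyl}-4-methoxybenzene (2-bromoallyl PMB ether)
Conditions: NaH, THF, 0 °C; PMBCl, Bu4NI (cat.), rt
Reagents that add atoms: 4-methoxybenzyl chloride, COc1ccc(CCl)cc1
Why: Williamson etherification of the primary alkoxide; the vinylic bromide is inert to alkoxide, and the PMB group is chosen because it can later be removed oxidatively beside silyl ethers.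

Step 4
Reactants: 4 (2Z)-3-methyl-6-oxohex-2-en-1-yl acetate; 6 2-bromoallyl PMB ether
Product: 8 racemic (2Z)-6-hydroxy-8-[(4-methoxybenzyl)oxy]-3-methyl-7-methylideneoct-2-en-1-yl acetate, via alkenylchromium dichloride 7 (not isolated)
Conditions: CrCl2 (4 equiv), NiCl2 (2 mol %), DMF, rt
Reagents that add atoms: none
Why: Nozaki–Hiyama–Kishi coupling: zerovalent nickel formed in situ inserts into the C–Br bond, transmetallation gives the trivalent chromium alkenyl 7, which adds to the aldehyde and leaves the acetate alone; the product is racemic at f, which is corrected in steps 5 and 6.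

Step 5
Reactants: 8 racemic (2Z)-6-hydroxy-8-[(4-methoxybenzyl)oxy]-3-methyl-7-methylideneoct-2-en-1-yl acetate
Product: 9 (2Z)-8-[(4-methoxybenzyl)oxy]-3-methyl-7-methylidene-6-oxooct-2-en-1-yl acetate
Conditions: Dess–Martin periodinane (1.3 equiv), NaHCO3, CH2Cl2, 0 °C
Reagents that add atoms: none
Why: Dess–Martin oxidation of the secondary allylic alcohol under buffered, non-nucleophilic conditions should give the α-methylene ketone without conjugate addition; it erases the uncontrolled f centre.

Step 6
Reactants: 9 (2Z)-8-[(4-methoxybenzyl)oxy]-3-methyl-7-methylidene-6-oxooct-2-en-1-yl acetate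
Product: 10 (2Z,6R)-6-hydroxy-8-[(4-methoxybenzyl)oxy]-3-methyl-7-methylideneoct-2-en-1-yl acetate
Conditions: (S)-Me-CBS oxazaborolidine (0.5 equiv), catecholborane (1.5 equiv), toluene, −78 °C
Reagents that add atoms: none
Why: Corey–Bakshi–Shibata reduction: the ketone binds the catalyst with its α-branched alkenyl group as the large and the CH2CH2 chain as the small substituent, so the (S)-catalyst should deliver hydride to give (R)-f; catecholborane at low temperature reduces 1,2 and does not hydroborate the alkenes or touch the acetate.

Step 7
Reactants: 10 (2Z,6R)-6-hydroxy-8-[(4-methoxybenzyl)oxy]-3-methyl-7-methylideneoct-2-en-1-yl acetate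
Product: 11 (2Z,6R)-8-[(4-methoxybenzyl)oxy]-3-methyl-7-methylidene-6-[(triethylsilyl)oxy]oct-2-en-1-yl acetate
Conditions: TESCl, imidazole, CH2Cl2, 0 °C
Reagents that add atoms: chlorotriethylsilane, CC[Si](Cl)(CC)CC
Why: Standard silylation; triethylsilyl is chosen for f because it must later be removed in the presence of two tert-butyldimethylsilyl ethers.

Step 8
Reactants: 11 (2Z,6R)-8-[(4-methoxybenzyl)oxy]-3-methyl-7-methylidene-6-[(triethylsilyl)oxy]oct-2-en-1-yl acetate
Product: 12 (2Z,6R)-8-[(4-methoxybenzyl)oxy]-3-methyl-7-methylidene-6-[(triethylsilyl)oxy]oct-2-en-1-ol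
Conditions: K2CO3 (0.5 equiv), MeOH, 0 °C
Reagents that add atoms: none
Why: Base-catalysed transesterification to methanol frees the primary allylic alcohol; the secondary TES ether and the PMB ether should be stable at 0 °C.

Step 9
Reactants: 12 (2Z,6R)-8-[(4-methoxybenzyl)oxy]-3-methyl-7-methylidene-6-[(triethylsilyl)oxy]oct-2-en-1-ol
Product: 13 (2Z,6R)-8-[(4-methoxybenzyl)oxy]-3-methyl-7-methylidene-6-[(triethylsilyl)oxy]oct-2-enal
Conditions: TEMPO (10 mol %), PhI(OAc)2 (1.1 equiv), CH2Cl2, rt
Reagents that add atoms: none
Why: Oxoammonium-mediated oxidation of the primary allylic alcohol under near-neutral conditions should give the (Z)-enal without Z to E isomerisation or over-oxidation; silyl and PMB ethers are inert.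

Step 10
Reactants: 14 (R)-4-benzyloxazolidin-2-one; 15 3-methylbutanoyl chloride
Product: 16 (R)-4-benzyl-3-(3-methylbutanoyl)oxazolidin-2-one
Conditions: n-BuLi, THF, −78 °C; then 15, −78 to 0 °C
Reagents that add atoms: none
Why: N-acylation of the lithiated oxazolidinone by the acid chloride, the standard preparation of Evans imides.

Step 11
Reactants: 16 (R)-4-benzyl-3-(3-methylbutanoyl)oxazolidin-2-one; 13 (2Z,6R)-8-[(4-methoxybenzyl)oxy]-3-methyl-7-methylidene-6-[(triethylsilyl)oxy]oct-2-enal
Product: 18 (R)-4-benzyl-3-[(2R,3S,4Z,8R)-3-hydroxy-10-[(4-methoxybenzyl)oxy]-5-methyl-9-methylidene-2-(propan-2-yl)-8-[(triethylsilyl)oxy]dec-4-enoyl]oxazolidin-2-one, via Z-dibutylboron enolate 17 (not isolated)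
Conditions: Bu2BOTf (1.2 equiv), iPr2NEt (1.4 equiv), CH2Cl2, −78 to 0 °C; 13, −78 to 0 °C; pH 7 buffer, MeOH, H2O2, 0 °C
Reagents that add atoms: none
Why: Evans syn-aldol: the (Z)-boron enolate 17 adds through a chair Zimmerman–Traxler transition state with the auxiliary carbonyl opposed to the enolate oxygen and the benzyl group shielding one face, so the (R)-auxiliary should give the (2R,3S) syn adduct, which is j and a as in the target; the aldehyde reacts at −78 °C faster than it can isomerise.

Step 12
Reactants: 18 the aldol adduct (imide with free hydroxyl at a)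
Product: 19 (2R,3S,4Z,8R)-3-hydroxy-N-methoxy-10-[(4-methoxybenzyl)oxy]-N,5-dimethyl-9-methylidene-2-(propan-2-yl)-8-[(triethylsilyl)oxy]dec-4-enamide
Conditions: MeNHOMe·HCl (3 equiv), AlMe3 (3 equiv), THF, −20 to 0 °C
Reagents that add atoms: N,O-dimethylhydroxylamine hydrochloride, CNOC.Cl
Why: Weinreb transamination: the aluminium amide is delivered to the exocyclic imide carbonyl with help from the aluminium alkoxide of the free a hydroxyl, releasing the auxiliary 14 for recovery; j and a are not affected.

Step 13
Reactants: 19 the hydroxy Weinreb amide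
Product: 20 (2R,3S,4Z,8R)-3-[(tert-butyldimethylsilyl)oxy]-N-methoxy-10-[(4-methoxybenzyl)oxy]-N,5-dimethyl-9-methylidene-2-(propan-2-yl)-8-[(triethylsilyl)oxy]dec-4-enamide
Conditions: TBSOTf, 2,6-lutidine, CH2Cl2, −78 to 0 °C
Reagents that add atoms: tert-butyldimethylsilyl triflate, CC(C)(C)[Si](C)(C)OS(=O)(=O)C(F)(F)F
Why: Silyl triflate with a hindered base silylates the hindered allylic alcohol quickly without ionising it; TBS at a outlasts the later TES removal.

Step 14
Reactants: 20 the TBS/TES-protected PMB ether
Product: 21 (2R,3S,4Z,8R)-3-[(tert-butyldimethylsilyl)oxy]-10-hydroxy-N-methoxy-N,5-dimethyl-9-methylidene-2-(propan-2-yl)-8-[(triethylsilyl)oxy]dec-4-enamide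
Conditions: DDQ (1.3 equiv), CH2Cl2/pH 7 buffer, 0 °C
Reagents that add atoms: none
Why: Oxidative PMB cleavage (hydride abstraction by DDQ, hydrolysis of the hemiacetal) at buffered pH should free the primary allylic alcohol while silyl ethers, amide and unconjugated alkenes survive.

Step 15
Reactants: 21 the primary allylic alcohol
Product: 23 (2R,3S,4Z,8R)-3-[(tert-butyldimethylsilyl)oxy]-10-chloro-N-methoxy-N,5-dimethyl-9-methylidene-2-(propan-2-yl)-8-[(triethylsilyl)oxy]dec-4-enamide, via allylic mesylate 22 (not isolated)
Conditions: MsCl, 2,4,6-collidine, LiCl, DMF, 0 °C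
Reagents that add atoms: lithium chloride, [Li+].[Cl-]
Why: Mesylation followed by chloride displacement in the same flask (SN2 at a primary allylic carbon) under weakly basic conditions; the two allyl termini are both CH2, so an SN2' pathway would give the same chloride.

Step 16
Reactants: 23 the chloro Weinreb amide
Product: 24 (2R,3S,4Z,8R)-3-[(tert-butyldimethylsilyl)oxy]-10-chloro-5-methyl-9-methylidene-2-(propan-2-yl)-8-[(triethylsilyl)oxy]dec-4-enal
Conditions: i-Bu2AlH (1.5 equiv), THF, −78 °C; aqueous potassium sodium tartrate
Reagents that add atoms: none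
Why: Hydride adds once to the Weinreb amide and the chelated tetrahedral intermediate collapses to the aldehyde only on work-up, so over-reduction is avoided; at −78 °C the allylic chloride is untouched and j should not epimerise, and 24 is used at once.

Step 17
Reactants: 24 (2R,3S,4Z,8R)-3-[(tert-butyldimethylsilyl)oxy]-10-chloro-5-methyl-9-methylidene-2-(propan-2-yl)-8-[(triethylsilyl)oxy]dec-4-enal
Product: 26 (1R,2S,3S,4Z,8R)-3-[(tert-butyldimethylsilyl)oxy]-5-methyl-9-methylidene-2-(propan-2-yl)-8-[(triethylsilyl)oxy]cyclodec-4-en-1-ol, via allylzinc 25 (not isolated)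
Conditions: Pd(PPh3)4 (10 mol %), Et2Zn (4 equiv), THF, rt, slow addition of 24 (final 0.005 M)
Reagents that add atoms: none
Why: Zerovalent palladium ionises the allylic chloride to a symmetrical 2-substituted π-allylpalladium species, and Et2Zn transmetallates it to the nucleophilic allylzinc 25, reversing the polarity of the allyl unit. The closest known reaction type is the palladium/diethylzinc umpolung allylation of aldehydes by allylic halides, which is known in intramolecular form for ten-membered carbocycles. The allylzinc adds to the aldehyde through a six-membered chair transition state; both allyl termini are CH2, so either mode forms the same h–i bond and leaves the exocyclic methylene on g. The ring closes in a 10-exo-trig attack on the carbonyl, and high dilution with slow addition should suppress oligomers while the Z alkene pre-folds the chain. The new stereocentre i is controlled by j: Felkin–Anh attack anti to the bulky silyloxy-bearing branch a, with isopropyl inside, is attack on the Re face and should give (R)-i with the hydroxyl syn to isopropyl. The step needs this facial selectivity and clean reaction at the aldehyde only. The α-stereocentre provides the facial bias, the TES ether sits on a carbon from which the allylzinc cannot β-eliminate, and silyl ethers and the trisubstituted alkene are inert to Et2Zn and the catalyst.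

Step 18
Reactants: 26 the cyclised homoallylic alcohol
Product: 27 the i-O-TBS ether of 26 (ten-membered ring; TBS ethers at a and i, TES ether at f, methylidene on g; a S, j S, i R, f R)
Conditions: TBSOTf, 2,6-lutidine, CH2Cl2, −78 to 0 °C
Reagents that add atoms: tert-butyldimethylsilyl triflate, CC(C)(C)[Si](C)(C)OS(=O)(=O)C(F)(F)F
Why: Silyl triflate protects the hindered i hydroxyl so that it cannot direct the later epoxidation and shares the final deprotection with a.

Step 19
Reactants: 27 the tris-silyl ether
Product: 28 the f alcohol (ten-membered ring; free allylic hydroxyl at f, TBS ethers at a and i, methylidene on g; a S, j S, i R, f R)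
Conditions: PPTS (0.2 equiv), MeOH/CH2Cl2, 0 °C
Reagents that add atoms: none
Why: Acid-catalysed methanolysis removes the secondary TES ether much faster than the two bulkier TBS ethers, so only the allylic f hydroxyl should be unveiled.

Step 20
Reactants: 28 the f alcohol
Product: 29 the spiro-epoxy alcohol (oxirane spiro-fused at g with CH2 k; epoxide oxygen erythro to the f hydroxyl; f R, g S; TBS ethers at a and i)
Conditions: VO(acac)2 (5 mol %), t-BuOOH (1.5 equiv), CH2Cl2, 0 °C to rt
Reagents that add atoms: tert-butyl hydroperoxide, CC(C)(C)OO
Why: Hydroxyl-directed epoxidation: the vanadate ester of the f alcohol delivers the peroxide oxygen to the adjacent methylene through a transition state with an O–C–C=C dihedral near 50°, in which the f hydrogen rather than ring carbon e eclipses the alkene substituent h (A1,2 strain, and an e–f–g–h torsion near 110° that the ring accommodates), which should give the erythro epoxy alcohol; the b=c alkene has no free hydroxyl near it and is not epoxidised.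

Step 21
Reactants: 29 the spiro-epoxy alcohol
Product: 30 [(1R,3R,4S,5S,6Z,10R)-3,5-bis[(tert-butyldimethylsilyl)oxy]-7-methyl-4-(propan-2-yl)-11-oxabicyclo[8.1.0]undec-6-en-1-yl]methanol
Conditions: t-BuOK (0.3 equiv), t-BuOH/THF, 0 °C to rt
Reagents that add atoms: none
Why: Payne rearrangement: the f alkoxide attacks the spiro carbon g from the side opposite its C–O bond (3-exo-tet), inverting g and releasing the primary alkoxide at k; because the two oxygens are erythro, the anti-periplanar arrangement places e and h gauche and the new epoxide is cis-fused, and equilibrium should favour the more substituted ring epoxide with a primary alcohol.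

Step 22
Reactants: 30 the epoxy alcohol
Product: 31 (1S,3R,4S,5S,6Z,10R)-3,5-bis[(tert-butyldimethylsilyl)oxy]-7-methyl-4-(propan-2-yl)-11-oxabicyclo[8.1.0]undec-6-ene-1-carbaldehyde
Conditions: Dess–Martin periodinane, NaHCO3, CH2Cl2, 0 °C
Reagents that add atoms: none
Why: Dess–Martin oxidation of the primary epoxy alcohol under buffered, non-basic conditions; g is quaternary, so the new aldehyde cannot epimerise.

Step 23
Reactants: 31 the bis-TBS epoxy aldehyde
Product: 32 (1S,3R,4S,5S,6Z,10R)-3,5-dihydroxy-7-methyl-4-(propan-2-yl)-11-oxabicyclo[8.1.0]undec-6-ene-1-carbaldehyde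
Conditions: HF·pyridine, pyridine, THF, 0 °C to rt
Reagents that add atoms: none
Why: Fluoride cleaves both secondary TBS ethers through Si–F bond formation; pyridine buffering avoids basic alkoxides next to the epoxy aldehyde and keeps the medium too weakly acidic for transannular epoxide opening, and a lactol from the i hydroxyl is not expected because the ring bonds at g and i that it would bridge are trans.

Step 24
Reactants: 32 the epoxy aldehyde diol
Product: 33 (1S,3R,4S,5S,6Z,10R)-1-formyl-7-methyl-4-(propan-2-yl)-11-oxabicyclo[8.1.0]undec-6-ene-3,5-diyl diacetate (target)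
Conditions: Ac2O, pyridine, DMAP (cat.), CH2Cl2, 0 °C to rt
Reagents that add atoms: acetic anhydride, CC(=O)OC(C)=O
Why: DMAP-catalysed acylation of the two hindered secondary alcohols; the conditions are mild enough for the epoxy aldehyde and no stereocentre is touched.

## Compound list

1 | neryl acetate, (2Z)-3,7-dimethylocta-2,6-dien-1-yl acetate | CC(=O)OC/C=C(/C)CCC=C(C)C | starting material
2 | racemic (2Z)-6,7-epoxy-3,7-dimethyloct-2-en-1-yl acetate | CC(=O)OC/C=C(/C)CCC1OC1(C)C | intermediate
3 | racemic (2Z)-6,7-dihydroxy-3,7-dimethyloct-2-en-1-yl acetate | CC(=O)OC/C=C(/C)CCC(O)C(C)(C)O | intermediate (not isolated)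
4 | (2Z)-3-methyl-6-oxohex-2-en-1-yl acetate | CC(=O)OC/C=C(/C)CCC=O | intermediate
5 | 2-bromoprop-2-en-1-ol | C=C(Br)CO | starting material
6 | 2-bromoallyl 4-methoxybenzyl ether | C=C(Br)COCc1ccc(OC)cc1 | intermediate
7 | dichloro{3-[(4-methoxybenzyl)oxy]prop-1-en-2-yl}chromium | C=C(COCc1ccc(OC)cc1)[Cr](Cl)Cl | intermediate (not isolated)
8 | racemic (2Z)-6-hydroxy-8-[(4-methoxybenzyl)oxy]-3-methyl-7-methylideneoct-2-en-1-yl acetate | CC(=O)OC/C=C(/C)CCC(O)C(=C)COCc1ccc(OC)cc1 | intermediate
9 | (2Z)-8-[(4-methoxybenzyl)oxy]-3-methyl-7-methylidene-6-oxooct-2-en-1-yl acetate | CC(=O)OC/C=C(/C)CCC(=O)C(=C)COCc1ccc(OC)cc1 | intermediate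
10 | (2Z,6R)-6-hydroxy-8-[(4-methoxybenzyl)oxy]-3-methyl-7-methylideneoct-2-en-1-yl acetate | CC(=O)OC/C=C(/C)CC[C@@H](O)C(=C)COCc1ccc(OC)cc1 | intermediate
11 | (2Z,6R)-8-[(4-methoxybenzyl)oxy]-3-methyl-7-methylidene-6-[(triethylsilyl)oxy]oct-2-en-1-yl acetate | CC(=O)OC/C=C(/C)CC[C@@H](O[Si](CC)(CC)CC)C(=C)COCc1ccc(OC)cc1 | intermediate
12 | (2Z,6R)-8-[(4-methoxybenzyl)oxy]-3-methyl-7-methylidene-6-[(triethylsilyl)oxy]oct-2-en-1-ol | OC/C=C(/C)CC[C@@H](O[Si](CC)(CC)CC)C(=C)COCc1ccc(OC)cc1 | intermediate
13 | (2Z,6R)-8-[(4-methoxybenzyl)oxy]-3-methyl-7-methylidene-6-[(triethylsilyl)oxy]oct-2-enal | O=C/C=C(/C)CC[C@@H](O[Si](CC)(CC)CC)C(=C)COCc1ccc(OC)cc1 | intermediate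
14 | (R)-4-benzyloxazolidin-2-one | O=C1N[C@H](Cc2ccccc2)CO1 | starting material
15 | 3-methylbutanoyl chloride | CC(C)CC(Cl)=O | starting material
16 | (R)-4-benzyl-3-(3-methylbutanoyl)oxazolidin-2-one | CC(C)CC(=O)N1[C@H](Cc2ccccc2)COC1=O | intermediate
17 | (Z)-dibutylboron enolate of 16 | CC(C)/C=C(\OB(CCCC)CCCC)N1[C@H](Cc2ccccc2)COC1=O | intermediate (not isolated)
18 | (R)-4-benzyl-3-[(2R,3S,4Z,8R)-3-hydroxy-10-[(4-methoxybenzyl)oxy]-5-methyl-9-methylidene-2-(propan-2-yl)-8-[(triethylsilyl)oxy]dec-4-enoyl]oxazolidin-2-one | O=C(N1[C@H](Cc2ccccc2)COC1=O)[C@H](C(C)C)[C@@H](O)/C=C(/C)CC[C@@H](O[Si](CC)(CC)CC)C(=C)COCc1ccc(OC)cc1 | intermediate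
19 | (2R,3S,4Z,8R)-3-hydroxy-N-methoxy-10-[(4-methoxybenzyl)oxy]-N,5-dimethyl-9-methylidene-2-(propan-2-yl)-8-[(triethylsilyl)oxy]dec-4-enamide | CON(C)C(=O)[C@H](C(C)C)[C@@H](O)/C=C(/C)CC[C@@H](O[Si](CC)(CC)CC)C(=C)COCc1ccc(OC)cc1 | intermediate
20 | 3-O-TBS ether of 19 | CON(C)C(=O)[C@H](C(C)C)[C@@H](O[Si](C)(C)C(C)(C)C)/C=C(/C)CC[C@@H](O[Si](CC)(CC)CC)C(=C)COCc1ccc(OC)cc1 | intermediate
21 | (2R,3S,4Z,8R)-3-[(tert-butyldimethylsilyl)oxy]-10-hydroxy-N-methoxy-N,5-dimethyl-9-methylidene-2-(propan-2-yl)-8-[(triethylsilyl)oxy]dec-4-enamide | CON(C)C(=O)[C@H](C(C)C)[C@@H](O[Si](C)(C)C(C)(C)C)/C=C(/C)CC[C@@H](O[Si](CC)(CC)CC)C(=C)CO | intermediate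
22 | 10-methanesulfonate of 21 | CON(C)C(=O)[C@H](C(C)C)[C@@H](O[Si](C)(C)C(C)(C)C)/C=C(/C)CC[C@@H](O[Si](CC)(CC)CC)C(=C)COS(C)(=O)=O | intermediate (not isolated)
23 | (2R,3S,4Z,8R)-3-[(tert-butyldimethylsilyl)oxy]-10-chloro-N-methoxy-N,5-dimethyl-9-methylidene-2-(propan-2-yl)-8-[(triethylsilyl)oxy]dec-4-enamide | CON(C)C(=O)[C@H](C(C)C)[C@@H](O[Si](C)(C)C(C)(C)C)/C=C(/C)CC[C@@H](O[Si](CC)(CC)CC)C(=C)CCl | intermediate
24 | (2R,3S,4Z,8R)-3-[(tert-butyldimethylsilyl)oxy]-10-chloro-5-methyl-9-methylidene-2-(propan-2-yl)-8-[(triethylsilyl)oxy]dec-4-enal | O=C[C@H](C(C)C)[C@@H](O[Si](C)(C)C(C)(C)C)/C=C(/C)CC[C@@H](O[Si](CC)(CC)CC)C(=C)CCl | intermediate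
25 | ethyl allylzinc derived from 24 (ethylzinc in place of chlorine) | O=C[C@H](C(C)C)[C@@H](O[Si](C)(C)C(C)(C)C)/C=C(/C)CC[C@@H](O[Si](CC)(CC)CC)C(=C)C[Zn]CC | intermediate (not isolated)
26 | (1R,2S,3S,4Z,8R)-3-[(tert-butyldimethylsilyl)oxy]-5-methyl-9-methylidene-2-(propan-2-yl)-8-[(triethylsilyl)oxy]cyclodec-4-en-1-ol | CC(C)(C)[Si](C)(C)O[C@H]1/C=C(/C)CC[C@@H](O[Si](CC)(CC)CC)C(=C)C[C@@H](O)[C@@H]1C(C)C | intermediate
27 | i-O-TBS ether of 26 (TBS at a and i, TES at f) | CC(C)(C)[Si](C)(C)O[C@H]1/C=C(/C)CC[C@@H](O[Si](CC)(CC)CC)C(=C)C[C@@H](O[Si](C)(C)C(C)(C)C)[C@@H]1C(C)C | intermediate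
28 | f alcohol (TBS at a and i, free hydroxyl at f, methylidene on g) | CC(C)(C)[Si](C)(C)O[C@H]1/C=C(/C)CC[C@@H](O)C(=C)C[C@@H](O[Si](C)(C)C(C)(C)C)[C@@H]1C(C)C | intermediate
29 | spiro-epoxy alcohol (oxirane on g and k, erythro to the f hydroxyl) | CC(C)(C)[Si](C)(C)O[C@H]1/C=C(/C)CC[C@@H](O)[C@@]2(CO2)C[C@@H](O[Si](C)(C)C(C)(C)C)[C@@H]1C(C)C | intermediate
30 | [(1R,3R,4S,5S,6Z,10R)-3,5-bis[(tert-butyldimethylsilyl)oxy]-7-methyl-4-(propan-2-yl)-11-oxabicyclo[8.1.0]undec-6-en-1-yl]methanol | CC(C)(C)[Si](C)(C)O[C@H]1/C=C(/C)CC[C@H]2O[C@@]2(CO)C[C@@H](O[Si](C)(C)C(C)(C)C)[C@@H]1C(C)C | intermediate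
31 | (1S,3R,4S,5S,6Z,10R)-3,5-bis[(tert-butyldimethylsilyl)oxy]-7-methyl-4-(propan-2-yl)-11-oxabicyclo[8.1.0]undec-6-ene-1-carbaldehyde | CC(C)(C)[Si](C)(C)O[C@H]1/C=C(/C)CC[C@H]2O[C@@]2(C=O)C[C@@H](O[Si](C)(C)C(C)(C)C)[C@@H]1C(C)C | intermediate
32 | (1S,3R,4S,5S,6Z,10R)-3,5-dihydroxy-7-methyl-4-(propan-2-yl)-11-oxabicyclo[8.1.0]undec-6-ene-1-carbaldehyde | O[C@H]1/C=C(/C)CC[C@H]2O[C@@]2(C=O)C[C@@H](O)[C@@H]1C(C)C | intermediate
33 | (1S,3R,4S,5S,6Z,10R)-1-formyl-7-methyl-4-(propan-2-yl)-11-oxabicyclo[8.1.0]undec-6-ene-3,5-diyl diacetate | CC(=O)O[C@H]1/C=C(/C)CC[C@H]2O[C@@]2(C=O)C[C@@H](OC(C)=O)[C@@H]1C(C)C | target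

## Step count and least certain steps

Total step count: 24 steps. Longest linear sequence: 22 steps (from 1 through steps 1, 2, 4 to 9 and 11 to 24); steps 3 and 10 are side branches.

**Step 17 (key step).** The most likely failure is poor facial discrimination at the aldehyde during ring closure. The Felkin preference from j is modest for an unsubstituted allylzinc and can be overridden by the folding of the ten-membered transition state. Intermolecular addition or ethyl transfer may also compete if the allylzinc concentration rises. Fallback: the closure is run from 24 as described and the alcohol mixture is carried on whatever its composition. The i-epimeric cyclodecenol F1 and 26 are oxidised together with Dess–Martin periodinane to the single β,γ-unsaturated cyclodecenone F2. This ketone is reduced under reagent control with the (S)-Me-CBS oxazaborolidine and catecholborane, with the α-branched j side as the large substituent. Control of i thus moves from the bond-forming event to a hydride delivery, and the sequence returns to the route at 26.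

**Step 6.** The most likely failure is insufficient enantioselection, because the catalyst must tell an α-branched alkenyl group from a CH2CH2 chain; conjugate reduction of the α-methylene ketone may also compete. Fallback: setting out from racemic 8 and omitting steps 5 and 6, a Sharpless kinetic resolution (Ti(OiPr)4, L-(+)-diisopropyl tartrate, t-BuOOH 0.6 equiv, molecular sieves, CH2Cl2, −20 °C) epoxidises the (6S)-enantiomer to the erythro epoxy alcohol F3. The (6R)-alcohol is left unreacted and is isolated as 10, where the route is rejoined.

**Step 12.** The most likely failure is attack of the aluminium amide on the ring carbonyl of the oxazolidinone, because the α-isopropyl group shields the exocyclic carbonyl; this would destroy the auxiliary instead of transferring the acyl group. Fallback: setting out from 18, hydrolysis with LiOH and H2O2 in THF/H2O at 0 °C gives the β-hydroxy acid F4 and recovered auxiliary. Coupling of the acid with N,O-dimethylhydroxylamine (EDCI, HOBt, iPr2NEt) returns to the route at 19.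

**Step 20.** The most likely failure is loss of facial control, if the ring adopts a conformation in which hydroxyl-directed delivery takes the threo course; the subsequent epoxide migration would then give the trans-fused epoxide. Fallback: setting out from 28, a Ph3SiOReO3-catalysed 1,3-transposition of the allylic alcohol gives the ring-cis primary allylic alcohol F5, which has the trisubstituted f=g alkene and a hydroxymethyl group on g. Sharpless asymmetric epoxidation (Ti(OiPr)4, D-(−)-diethyl tartrate, t-BuOOH) then places the epoxide under reagent control and returns to the route at 30, bypassing steps 20 and 21.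

**Step 23.** The most likely failure is degradation of the α,β-epoxy aldehyde during fluoride treatment, either by transannular attack of the b=c alkene on the activated epoxide or by hydrate and base-type processes; cleavage of the two hindered silyl ethers may also be incomplete. Fallback: the order of operations is changed. Setting out from 30, both silyl ethers are removed first with TBAF in THF to give the epoxy triol F6. The primary alcohol is then oxidised selectively with TEMPO and PhI(OAc)2, which returns to the route at 32.

## Further compounds

F1 | step 17 | i-epimer of 26, (1S,2S,3S,4Z,8R)-3-[(tert-butyldimethylsilyl)oxy]-5-methyl-9-methylidene-2-(propan-2-yl)-8-[(triethylsilyl)oxy]cyclodec-4-en-1-ol | CC(C)(C)[Si](C)(C)O[C@H]1/C=C(/C)CC[C@@H](O[Si](CC)(CC)CC)C(=C)C[C@H](O)[C@@H]1C(C)C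
F2 | step 17 | cyclodecenone from oxidation of 26 and F1 at i | CC(C)(C)[Si](C)(C)O[C@H]1/C=C(/C)CC[C@@H](O[Si](CC)(CC)CC)C(=C)CC(=O)[C@@H]1C(C)C
F3 | step 6 | erythro epoxy alcohol from the (6S)-enantiomer of 8 | CC(=O)OC/C=C(/C)CC[C@H](O)[C@@]1(COCc2ccc(OC)cc2)CO1
F4 | step 12 | (2R,3S,4Z,8R)-3-hydroxy-10-[(4-methoxybenzyl)oxy]-5-methyl-9-methylidene-2-(propan-2-yl)-8-[(triethylsilyl)oxy]dec-4-enoic acid | OC(=O)[C@H](C(C)C)[C@@H](O)/C=C(/C)CC[C@@H](O[Si](CC)(CC)CC)C(=C)COCc1ccc(OC)cc1
F5 | step 20 | ring-cis primary allylic alcohol (f=g alkene, hydroxymethyl on g, TBS ethers at a and i) | CC(C)(C)[Si](C)(C)O[C@H]1/C=C(/C)CC/C=C(CO)\C[C@@H](O[Si](C)(C)C(C)(C)C)[C@@H]1C(C)C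
F6 | step 23 | epoxy triol (free hydroxyls at a, i and k) | O[C@H]1/C=C(/C)CC[C@H]2O[C@@]2(CO)C[C@@H](O)[C@@H]1C(C)C
A1 | alternative 1 | ten-membered dienetriol with isopropenyl on j | O[C@H]1/C=C(/C)CC/C=C(CO)\C[C@@H](O)[C@@H]1C(C)=C
A2 | alternative 1 | thirteen-membered bis-allylic ether with hydroxyls at i and k | O1C/C=C(/C)CC/C=C(CO)\C[C@@H](O)/C=C(\C)C1
A3 | alternative 2 | (Z,Z)-cyclodeca-2,6-dienone with silyloxy groups at i and k | O=C1/C=C(/C)CC/C=C(CO[Si](C)(C)C(C)(C)C)\C[C@@H](O[Si](C)(C)C(C)(C)C)[C@@H]1C(C)C
A4 | alternative 2 | cis-fused bicyclo[5.3.0]decene with bridgehead hydroxyl at a and mesylate on f | O[C@]12C=C(C)CC[C@@H](OS(C)(=O)=O)[C@@]1(CO[Si](C)(C)C(C)(C)C)C[C@@H](O[Si](C)(C)C(C)(C)C)[C@@H]2C(C)C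
A5 | alternative 3 | ten-membered (Z,Z)-diene acetonide | CC1(C)O[C@H]2/C=C(/C)CC/C=C(CO[Si](C)(C)C(C)(C)C)\C[C@@H](O1)[C@@H]2C(C)C
A6 | alternative 3 | eleven-membered sulfone with sulfur between b and c (epimers at the sulfur-bearing methine c) | CC1(C)O[C@H]2CS(=O)(=O)C(C)CC/C=C(CO[Si](C)(C)C(C)(C)C)\C[C@@H](O1)[C@@H]2C(C)C
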